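**Strategy.** Manuifolin D is cut at the C3–C1' bond between ring C and ring B. Its only stereocentre, C3, is a tertiary CH flanked by C4H2 and by C2, which carries O1. Writing C2 as a lactone carbonyl turns rings A/C into a dihydroumbelliferone whose C3 can become a planar α-acyl radical with two unlike neighbours. A chiral nickel catalyst then couples racemic 3-bromo-7-SEM-oxychroman-2-one with a fully substituted ring-B arylzinc iodide, joining the halves and fixing (R)-C3 in one enantioconvergent operation. Lactone reduction, Mitsunobu closure of ring C at O1–C2 and fluoride removal of both SEM groups finish the synthesis.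

Key step: step 9

Remark: SEM = 2-(trimethylsilyl)ethoxymethyl and prenyl = 3-methylbut-2-en-1-yl; the pybox antipode is assumed to be the one that correlation of the chiroptical sign of 17 with known (3R)-isoflavans identifies as R-selective, and all SMILES show that enantiomer.

## Route

Step 1
Reactants: 1 umbelliferone (7-hydroxy-2H-chromen-2-one)
Product: 2 7-(SEM-oxy)-2H-chromen-2-one
Conditions: SEMCl, iPr2NEt, DMF, 0 °C to rt
Reagents that add atoms: 2-(trimethylsilyl)ethoxymethyl chloride (SEMCl), C[Si](C)(C)CCOCCl
Why: O-alkylation of the acidic 7-OH with the alkoxymethyl chloride (SEM protection) is routine and gives an acetal that should survive hydrogenation, enolate, organozinc and hydride chemistry and leave with fluoride.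

Step 2
Reactants: 2 7-(SEM-oxy)-2H-chromen-2-one
Product: 3 7-(SEM-oxy)chroman-2-one
Conditions: H2 (3 atm), 10% Pd/C, EtOAc, rt
Reagents that add atoms: none
Why: Heterogeneous catalytic hydrogenation saturates the conjugated C3=C4 bond of a coumarin without touching the arene, the lactone or the non-benzylic SEM acetal.

Step 3
Reactants: 3 7-(SEM-oxy)chroman-2-one
Product: 5 rac-3-bromo-7-(SEM-oxy)chroman-2-one, via silyl ketene acetal 4 (not isolated)
Conditions: LiHMDS added to 3 and TMSCl, THF, −78 °C; volatiles removed; then NBS, THF, −78 °C; neutral work-up, rapid filtration through silica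
Reagents that add atoms: N-bromosuccinimide, O=C1CCC(=O)N1Br; chlorotrimethylsilane (atoms kept only in intermediate 4), C[Si](C)(C)Cl
Why: Enolisation with in situ silylation captures the lactone enolate as its silyl ketene acetal before the aryl ester can ring-open or self-condense, and electrophilic α-bromination of that acetal by NBS is much faster than bromination of the alkoxy arene, the product then being kept away from base because HBr loss would regenerate the coumarin.

Step 4
Reactants: 6 4-bromoresorcinol, 7 prenyl bromide (1-bromo-3-methylbut-2-ene)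
Product: 8 2-bromo-5-(prenyloxy)phenol
Conditions: 7 (0.95 equiv), K2CO3, acetone, rt; chromatographic removal of the regioisomer and the bis-ether
Reagents that add atoms: none
Why: Williamson ether synthesis is expected to favour the hydroxyl para to bromine, because the hydroxyl ortho to bromine is shielded and its phenoxide is the weaker nucleophile, and the minor isomer is separable.

Step 5
Reactants: 8 2-bromo-5-(prenyloxy)phenol
Product: 9 1-bromo-4-(prenyloxy)-2-(SEM-oxy)benzene
Conditions: SEMCl, iPr2NEt, Bu4NI (cat.), CH2Cl2, 0 °C to rt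
Reagents that add atoms: 2-(trimethylsilyl)ethoxymethyl chloride (SEMCl), C[Si](C)(C)CCOCCl
Why: SEM protection (O-alkylation) of the remaining phenol gives an acetal that cannot migrate to an ortho carbanion, assists the later metalation and is removed by fluoride.

Step 6
Reactants: 9 1-bromo-4-(prenyloxy)-2-(SEM-oxy)benzene
Product: 10 4-bromo-2-(2-methylbut-3-en-2-yl)-5-(SEM-oxy)phenol
Conditions: N,N-diethylaniline (degassed), 190 °C, Ar, stopped at full conversion
Reagents that add atoms: none
Why: The aromatic Claisen rearrangement ([3,3]-sigmatropic shift followed by tautomerisation) delivers the prenyl unit with allylic inversion to an ortho carbon, and C5' is expected to be chosen because C3' is crowded between two oxygens and the para carbon carries bromine, while the basic solvent suppresses acid-promoted ring closure of the new ortho-allyl phenol.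

Step 7
Reactants: 10 4-bromo-2-(2-methylbut-3-en-2-yl)-5-(SEM-oxy)phenol, 7 prenyl bromide
Product: 11 1-bromo-5-(2-methylbut-3-en-2-yl)-4-(prenyloxy)-2-(SEM-oxy)benzene
Conditions: Cs2CO3, DMF, rt
Reagents that add atoms: none
Why: Williamson ether synthesis with the caesium phenoxide in DMF should O-alkylate the single free hydroxyl cleanly despite the neighbouring quaternary carbon.

Step 8
Reactants: 11 1-bromo-5-(2-methylbut-3-en-2-yl)-4-(prenyloxy)-2-(SEM-oxy)benzene
Product: 13 [5-(2-methylbut-3-en-2-yl)-4-(prenyloxy)-2-(SEM-oxy)phenyl]zinc iodide, via aryllithium 12 (not isolated)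
Conditions: t-BuLi (2.0 equiv), THF, −78 °C; then ZnI2 (1.1 equiv) in THF, −78 to 0 °C; solution titrated and used at once
Reagents that add atoms: zinc iodide, I[Zn]I; tert-butyllithium (lithium kept only in intermediate 12), [Li]C(C)(C)C
Why: Bromine–lithium exchange with two equivalents of t-BuLi is fast at −78 °C, is assisted by the ortho acetal oxygen and leaves no alkyl bromide behind, and transmetalation with ZnI2 gives a weakly basic arylzinc that tolerates the ethers and olefins and later the lactone.

Step 9
Reactants: 5 rac-3-bromo-7-(SEM-oxy)chroman-2-one, 13 [5-(2-methylbut-3-en-2-yl)-4-(prenyloxy)-2-(SEM-oxy)phenyl]zinc iodide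
Product: 14 (3R)-3-[5-(2-methylbut-3-en-2-yl)-4-(prenyloxy)-2-(SEM-oxy)phenyl]-7-(SEM-oxy)chroman-2-one
Conditions: NiCl2·glyme (10 mol %), chiral pybox ligand (13 mol %), glyme/THF, −30 °C, 13 (1.3 equiv), no base; cold aq. NH4Cl; short silica plug, carried on at once
Reagents that add atoms: none
Why: Proposed new method: transmetalation from 13 should give a ligated aryl-nickel(I) species that takes bromine from both antipodes of 5, so the two enantiomers collapse to one flat C3 radical stabilised by the lactone carbonyl, which is trapped at the chiral aryl-nickel(II) centre before reductive elimination from nickel(III) forms C3–C1'. The closest known reaction type is the nickel/pybox enantioconvergent Negishi arylation of racemic acyclic α-bromo ketones with arylzinc iodides, together with the Hiyama arylation of racemic α-bromo esters, whereas a six-membered aryl lactone and an ortho-alkoxy arylzinc are extensions not yet demonstrated. No ring is closed in this step. The new stereocentre C3 is controlled by the chiral ligand on nickel, which should tell the two faces of the radical apart because the rigid ring presents the C2 carbonyl on one side and the C4 methylene on the other. The step needs enantiofacial selection and cross-coupling ahead of HBr loss to coumarin 2 and of enolisation of 14, and the substrate and conditions secure this through the cyclic constraint, the weakly basic zinc reagent, the absence of added base and the low temperature. The two B-ring olefins lie meta and para to C1' and cannot reach the radical or the metal.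

Step 10
Reactants: 14 (3R)-3-aryl-7-(SEM-oxy)chroman-2-one
Product: 15 (2R)-3-[2-hydroxy-4-(SEM-oxy)phenyl]-2-[5-(2-methylbut-3-en-2-yl)-4-(prenyloxy)-2-(SEM-oxy)phenyl]propan-1-ol
Conditions: LiBH4, THF, −20 to 0 °C; aq. NH4Cl
Reagents that add atoms: none
Why: Hydride reduction of the activated aryl lactone by LiBH4 is rapid in the cold and frees the O1 phenol and the C2 primary alcohol in one operation, and as in the reductive cleavage of α-aryl acyl auxiliaries the weakly basic conditions should leave the α-aryl centre unenolised.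

Step 11
Reactants: 15 (2R)-2,3-diarylpropan-1-ol with free O1 phenol
Product: 16 (3R)-3-[5-(2-methylbut-3-en-2-yl)-4-(prenyloxy)-2-(SEM-oxy)phenyl]-7-(SEM-oxy)chroman (7,2'-bis-SEM manuifolin D)
Conditions: PPh3, DIAD, THF (0.02 M), 0 °C to rt
Reagents that add atoms: none
Why: Intramolecular Mitsunobu etherification lets the only free phenol, O1, displace the activated primary oxygen at C2 in a 6-exo-tet SN2 closure of ring C, and no bond to C3 is broken so the R configuration is retained.

Step 12
Reactants: 16 7,2'-bis-SEM manuifolin D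
Product: 17 manuifolin D, (3R)-3-[2-hydroxy-5-(2-methylbut-3-en-2-yl)-4-(prenyloxy)phenyl]chroman-7-ol
Conditions: TBAF (excess), THF/DMPU, 4 Å MS, 60 °C, slow Ar purge; aq. NH4Cl
Reagents that add atoms: none
Why: Fluoride attacks silicon and both SEM acetals fragment to fluorotrimethylsilane, ethene and formaldehyde (fluoride-induced SEM cleavage) without any acid, so the acid-labile aryl prenyl ether and the two olefins should survive, the gas purge removing formaldehyde before it can alkylate the electron-rich phenoxides.

## Compound list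

1 | umbelliferone (7-hydroxy-2H-chromen-2-one) | O=c1ccc2ccc(O)cc2o1 | starting material
2 | 7-(SEM-oxy)-2H-chromen-2-one | O=c1ccc2ccc(OCOCC[Si](C)(C)C)cc2o1 | intermediate
3 | 7-(SEM-oxy)chroman-2-one | O=C1CCc2ccc(OCOCC[Si](C)(C)C)cc2O1 | intermediate
4 | 2-(trimethylsilyloxy)-7-(SEM-oxy)-4H-chromene (silyl ketene acetal) | C[Si](C)(C)OC1=CCc2ccc(OCOCC[Si](C)(C)C)cc2O1 | intermediate
5 | rac-3-bromo-7-(SEM-oxy)chroman-2-one | O=C1Oc2cc(OCOCC[Si](C)(C)C)ccc2CC1Br | intermediate
6 | 4-bromoresorcinol | Oc1ccc(Br)c(O)c1 | starting material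
7 | prenyl bromide (1-bromo-3-methylbut-2-ene) | CC(C)=CCBr | starting material
8 | 2-bromo-5-(prenyloxy)phenol | CC(C)=CCOc1ccc(Br)c(O)c1 | intermediate
9 | 1-bromo-4-(prenyloxy)-2-(SEM-oxy)benzene | CC(C)=CCOc1ccc(Br)c(OCOCC[Si](C)(C)C)c1 | intermediate
10 | 4-bromo-2-(2-methylbut-3-en-2-yl)-5-(SEM-oxy)phenol | C=CC(C)(C)c1cc(Br)c(OCOCC[Si](C)(C)C)cc1O | intermediate
11 | 1-bromo-5-(2-methylbut-3-en-2-yl)-4-(prenyloxy)-2-(SEM-oxy)benzene | C=CC(C)(C)c1cc(Br)c(OCOCC[Si](C)(C)C)cc1OCC=C(C)C | intermediate
12 | [5-(2-methylbut-3-en-2-yl)-4-(prenyloxy)-2-(SEM-oxy)phenyl]lithium | C=CC(C)(C)c1cc([Li])c(OCOCC[Si](C)(C)C)cc1OCC=C(C)C | intermediate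
13 | [5-(2-methylbut-3-en-2-yl)-4-(prenyloxy)-2-(SEM-oxy)phenyl]zinc iodide | C=CC(C)(C)c1cc([Zn]I)c(OCOCC[Si](C)(C)C)cc1OCC=C(C)C | intermediate
14 | (3R)-3-[5-(2-methylbut-3-en-2-yl)-4-(prenyloxy)-2-(SEM-oxy)phenyl]-7-(SEM-oxy)chroman-2-one | C=CC(C)(C)c1cc([C@@H]2C(=O)Oc3cc(OCOCC[Si](C)(C)C)ccc3C2)c(OCOCC[Si](C)(C)C)cc1OCC=C(C)C | intermediate
15 | (2R)-3-[2-hydroxy-4-(SEM-oxy)phenyl]-2-[5-(2-methylbut-3-en-2-yl)-4-(prenyloxy)-2-(SEM-oxy)phenyl]propan-1-ol | C=CC(C)(C)c1cc([C@H](CO)Cc2ccc(OCOCC[Si](C)(C)C)cc2O)c(OCOCC[Si](C)(C)C)cc1OCC=C(C)C | intermediate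
16 | (3R)-3-[5-(2-methylbut-3-en-2-yl)-4-(prenyloxy)-2-(SEM-oxy)phenyl]-7-(SEM-oxy)chroman | C=CC(C)(C)c1cc([C@@H]2COc3cc(OCOCC[Si](C)(C)C)ccc3C2)c(OCOCC[Si](C)(C)C)cc1OCC=C(C)C | intermediate
17 | manuifolin D | C=CC(C)(C)c1cc([C@@H]2COc3cc(O)ccc3C2)c(O)cc1OCC=C(C)C | target

## Step count and risks

Total step count: 12. Longest linear sequence: 9 steps (steps 4 to 12, from 4-bromoresorcinol); the ring-A branch (steps 1 to 3) joins at step 9.

**Step 9.** The untested pairing of a six-membered aryl lactone with an ortho-alkoxy arylzinc may give poor facial selection at the C3 radical, or radical capture may be slow so that reduction of 5 or HBr loss to the coumarin takes over. The new centre may also erode by enolisation. The fallback sets the centre by auxiliary-controlled alkylation, a known way to isoflavans in which C3–C4 is formed; it sets out from aryl bromide 11 and returns at diol 15.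

- Ring-B acyl piece: palladium-catalysed arylation of the Reformatsky reagent of ethyl bromoacetate with 11 (Pd(dba)2, Q-Phos, THF, rt) should give the ethyl arylacetate F1. LiOH hydrolysis gives the arylacetic acid F2. Its pivaloyl mixed anhydride with lithiated (R)-4-benzyl-2-oxazolidinone (bought) gives the N-acyl oxazolidinone F3.
- Ring-A electrophile, from bought 2,4-dihydroxybenzaldehyde: SEMCl/iPr2NEt at the non-chelated 4-OH gives 2-hydroxy-4-(SEM-oxy)benzaldehyde F4. Allyl bromide/K2CO3 gives the 2-allyl ether F5, NaBH4 the benzyl alcohol F6, and CBr4/PPh3 the benzyl bromide F7, used fresh.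
- Union and return: the sodium Z-enolate of F3 (NaHMDS, THF, −78 °C) is alkylated by F7 on the face away from the auxiliary benzyl group. Because the aryl group sits where methyl sits in the propionyl series, the (R)-auxiliary should give the (R)-configured alkylated imide F8. LiBH4 then releases the auxiliary and gives the O1-allyl alcohol F9. Pd(PPh3)4/morpholine removes the allyl group, which is expected to react well ahead of the trisubstituted prenyl ether, and delivers 15. Steps 11 and 12 follow unchanged.

**Step 6.** At 190 °C the new ortho-(1,1-dimethylallyl)phenol may ring-close to a dihydrobenzofuran, isomerise by an abnormal Claisen pathway or lose its C5 unit, and part of the material may migrate to the crowded C3'. The fallback makes the C5'–C bond by cross-coupling at a predefined carbon with no thermal step; it sets out from 6 and returns at phenol 10.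

- TIPSCl/imidazole (DMF, 0 °C) should silylate the hydroxyl remote from bromine to give 2-bromo-5-(triisopropylsilyloxy)phenol F10.
- SEMCl/iPr2NEt gives the silyl SEM bis-ether F11, and TBAF at 0 °C removes only the aryl silyl ether to give 4-bromo-3-(SEM-oxy)phenol F12.
- NIS (MeCN, 0 °C) iodinates ortho to the free hydroxyl and para to the SEM ether to give 4-bromo-2-iodo-5-(SEM-oxy)phenol F13.
- A ligand-controlled branch-selective Suzuki–Miyaura coupling of prenylboronic acid pinacol ester at the C–I bond (Pd/biarylphosphine, aq. K3PO4, THF, 40 °C) installs the 1,1-dimethylallyl group and gives 10.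

**Step 3.** Deprotonation of the aryl-ester lactone may be accompanied by attack of the amide at the carbonyl, ring-opening of the enolate or self-condensation, and over-bromination or HBr loss may follow. The fallback makes the enolate equivalent by conjugate reduction without base; it sets out from coumarin 2 and returns at 5. Rhodium-catalysed 1,4-hydrosilylation of 2 (RhCl(PPh3)3, Et3SiH, toluene, 60 °C) should give the triethylsilyl ketene acetal F14 directly, and this is brominated with NBS in THF at −78 °C to give 5.

## Further compounds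

F1 | step 9 | ethyl 2-[5-(2-methylbut-3-en-2-yl)-4-(prenyloxy)-2-(SEM-oxy)phenyl]acetate | CCOC(=O)Cc1cc(C(C)(C)C=C)c(OCC=C(C)C)cc1OCOCC[Si](C)(C)C
F2 | step 9 | 2-[5-(2-methylbut-3-en-2-yl)-4-(prenyloxy)-2-(SEM-oxy)phenyl]acetic acid | OC(=O)Cc1cc(C(C)(C)C=C)c(OCC=C(C)C)cc1OCOCC[Si](C)(C)C
F3 | step 9 | (4R)-4-benzyl-3-{2-[5-(2-methylbut-3-en-2-yl)-4-(prenyloxy)-2-(SEM-oxy)phenyl]acetyl}-1,3-oxazolidin-2-one | O=C(Cc1cc(C(C)(C)C=C)c(OCC=C(C)C)cc1OCOCC[Si](C)(C)C)N1C(=O)OC[C@H]1Cc1ccccc1
F4 | step 9 | 2-hydroxy-4-(SEM-oxy)benzaldehyde | O=Cc1ccc(OCOCC[Si](C)(C)C)cc1O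
F5 | step 9 | 2-(allyloxy)-4-(SEM-oxy)benzaldehyde | C=CCOc1cc(OCOCC[Si](C)(C)C)ccc1C=O
F6 | step 9 | [2-(allyloxy)-4-(SEM-oxy)phenyl]methanol | C=CCOc1cc(OCOCC[Si](C)(C)C)ccc1CO
F7 | step 9 | 2-(allyloxy)-1-(bromomethyl)-4-(SEM-oxy)benzene | C=CCOc1cc(OCOCC[Si](C)(C)C)ccc1CBr
F8 | step 9 | (4R)-4-benzyl-3-{(2R)-3-[2-(allyloxy)-4-(SEM-oxy)phenyl]-2-[5-(2-methylbut-3-en-2-yl)-4-(prenyloxy)-2-(SEM-oxy)phenyl]propanoyl}-1,3-oxazolidin-2-one | C=CC(C)(C)c1cc([C@H](C(=O)N2C(=O)OC[C@H]2Cc2ccccc2)Cc2ccc(OCOCC[Si](C)(C)C)cc2OCC=C)c(OCOCC[Si](C)(C)C)cc1OCC=C(C)C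
F9 | step 9 | (2R)-3-[2-(allyloxy)-4-(SEM-oxy)phenyl]-2-[5-(2-methylbut-3-en-2-yl)-4-(prenyloxy)-2-(SEM-oxy)phenyl]propan-1-ol | C=CC(C)(C)c1cc([C@H](CO)Cc2ccc(OCOCC[Si](C)(C)C)cc2OCC=C)c(OCOCC[Si](C)(C)C)cc1OCC=C(C)C
F10 | step 6 | 2-bromo-5-(triisopropylsilyloxy)phenol | CC(C)[Si](Oc1ccc(Br)c(O)c1)(C(C)C)C(C)C
F11 | step 6 | 1-bromo-2-(SEM-oxy)-4-(triisopropylsilyloxy)benzene | CC(C)[Si](Oc1ccc(Br)c(OCOCC[Si](C)(C)C)c1)(C(C)C)C(C)C
F12 | step 6 | 4-bromo-3-(SEM-oxy)phenol | Oc1ccc(Br)c(OCOCC[Si](C)(C)C)c1
F13 | step 6 | 4-bromo-2-iodo-5-(SEM-oxy)phenol | Oc1cc(OCOCC[Si](C)(C)C)c(Br)cc1I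
F14 | step 3 | 2-(triethylsilyloxy)-7-(SEM-oxy)-4H-chromene | CC[Si](CC)(CC)OC1=CCc2ccc(OCOCC[Si](C)(C)C)cc2O1
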